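**Plan**

1. Numbering and enabling feature: ring C is the lactone (O1, C2 carbonyl, C3, C4, C5), ring A the 4-hydroxy-3-methoxyphenyl group on the C3 benzyl carbon C7, ring B the 4-hydroxy-3,5-dimethoxyphenyl group on the C4 benzyl arm. The tertiary C3–OH sits next to C7, a CH2 benzylic to para-oxygenated ring A, so C3–O can be made as one bond of an oxirane over C3 and C7 whose benzylic C7–O bond is then reduced away.
2. Retrosynthetic cuts, in order: the two phenolic O–benzyl bonds; O1–C2 (lactonisation of a C2 acid onto C5–OH); C7–H (hydride opening of the oxirane); C3–O and C7–O (epoxidation of the C3=C7 alkene of an E-allylic alcohol, C2 as CH2OH, C5 as silyl ether); C3=C7 (aldol condensation of an (R)-4-benzyl lactone with O-benzylvanillin); C4–H and the C4–CH2(ring B) bond (asymmetric hydrogenation of a Stobbe half-ester).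
3. Forward order: ring B aldehyde and dimethyl succinate give the half-ester; hydrogenation and reduction close ring C a first time; ring A is joined by aldol condensation; ring C is opened to the open-chain allylic alcohol; the oxirane is formed and opened; C2 is oxidised; ring C is closed again; the benzyl ethers are removed.
4. Stereochemistry: C4 comes from the rhodium–bisphosphine hydrogenation (R in 5–15, S from 16 on, by a change of priority order only). C3 comes from the titanium–tartrate epoxidation with L-(+)-diethyl tartrate under reagent control on the open chain. The C7 centre of the oxirane is transient.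

Key step: step 11

Assumption: the (S,S) antipode of Et-DuPhos is taken as the one that gives the R acid 5 (chelate model for itaconate half-esters); if the sense proved opposite, the (R,R) ligand would be used with no other change.

**Route**

Step 1
Reactants: 1 syringaldehyde
Product: 2 4-(benzyloxy)-3,5-dimethoxybenzaldehyde
Conditions: BnBr, K2CO3, DMF, 60 °C
Reagents that add atoms: benzyl bromide, BrCc1ccccc1
Why: Williamson etherification of the acidic, flanked phenol under carbonate is routine and masks it as an ether that is removed by hydrogenolysis at the end.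

Step 2
Reactants: 2 4-(benzyloxy)-3,5-dimethoxybenzaldehyde; 3 dimethyl succinate
Product: 4 (3E)-4-[4-(benzyloxy)-3,5-dimethoxyphenyl]-3-(methoxycarbonyl)but-3-enoic acid
Conditions: NaOMe, MeOH, reflux; then aq. HCl
Reagents that add atoms: none
Why: The Stobbe condensation runs through a paraconic lactone whose base-induced opening should give the half-ester with the free acid on the CH2 arm and the aryl group trans to the ester (E).

Step 3
Reactants: 4 (3E)-4-[4-(benzyloxy)-3,5-dimethoxyphenyl]-3-(methoxycarbonyl)but-3-enoic acid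
Product: 5 (3R)-4-[4-(benzyloxy)-3,5-dimethoxyphenyl]-3-(methoxycarbonyl)butanoic acid
Conditions: [Rh(cod)2]BF4 (1 mol %), (S,S)-Et-DuPhos (1.1 mol %), NaOMe (0.1 equiv), H2 (5 bar), MeOH, rt
Reagents that add atoms: none
Why: In this rhodium–bisphosphine asymmetric hydrogenation of an itaconate-type half-ester, carboxylate and alkene chelate monovalent rhodium and hydrogen is added to one enantioface, which sets the future C4 as R, while the homogeneous catalyst leaves the benzyl ether alone.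

Step 4
Reactants: 5 (3R)-4-[4-(benzyloxy)-3,5-dimethoxyphenyl]-3-(methoxycarbonyl)butanoic acid
Product: 7 (4R)-4-{[4-(benzyloxy)-3,5-dimethoxyphenyl]methyl}oxolan-2-one, via hydroxy acid 6 (not isolated)
Conditions: KOH (1 equiv), EtOH; CaCl2, NaBH4, −10 °C to rt; then 3 M HCl
Reagents that add atoms: none
Why: Calcium borohydride reduces the methyl ester while the potassium carboxylate is inert, and acidification closes the γ-lactone by 5-exo-trig acyl substitution without touching the stereocentre.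

Step 5
Reactants: 7 (4R)-4-{[4-(benzyloxy)-3,5-dimethoxyphenyl]methyl}oxolan-2-one; 8 4-(benzyloxy)-3-methoxybenzaldehyde
Product: 9 (4R)-3-{[4-(benzyloxy)-3-methoxyphenyl](hydroxy)methyl}-4-{[4-(benzyloxy)-3,5-dimethoxyphenyl]methyl}oxolan-2-one (mixture of diastereomers at C3 and the carbinol carbon)
Conditions: LiN(SiMe3)2, THF, −78 °C; then 8; aq. NH4Cl
Reagents that add atoms: none
Why: Aldol addition of the lithium lactone enolate to the aromatic aldehyde forms the C3–C7 bond; the two new centres need no control because both are erased in step 6.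

Step 6
Reactants: 9 (4R)-3-{[4-(benzyloxy)-3-methoxyphenyl](hydroxy)methyl}-4-{[4-(benzyloxy)-3,5-dimethoxyphenyl]methyl}oxolan-2-one
Product: 11 (3E,4R)-3-{[4-(benzyloxy)-3-methoxyphenyl]methylidene}-4-{[4-(benzyloxy)-3,5-dimethoxyphenyl]methyl}oxolan-2-one, via mesylate 10 (not isolated)
Conditions: MsCl, Et3N, CH2Cl2, 0 °C; then DBU, rt
Reagents that add atoms: none
Why: Mesylation and E1cB elimination should funnel all aldol diastereomers into the conjugated benzylidene lactone as its thermodynamic E isomer (aryl anti to the carbonyl).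

Step 7
Reactants: 11 (3E,4R)-3-{[4-(benzyloxy)-3-methoxyphenyl]methylidene}-4-{[4-(benzyloxy)-3,5-dimethoxyphenyl]methyl}oxolan-2-one
Product: 12 (2E)-2-[(2R)-1-[4-(benzyloxy)-3,5-dimethoxyphenyl]-3-hydroxypropan-2-yl]-3-[4-(benzyloxy)-3-methoxyphenyl]-N-methoxy-N-methylprop-2-enamide
Conditions: MeNH(OMe)·HCl, AlMe3, CH2Cl2, 0 °C to rt; aq. KNaC4H4O6; crude product used at once
Reagents that add atoms: N,O-dimethylhydroxylamine hydrochloride, CNOC.Cl
Why: Weinreb aminolysis of the lactone by the aluminium amide is an acyl substitution that opens ring C, frees C5–OH and so tells the two chain ends apart with the alkene geometry unchanged.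

Step 8
Reactants: 12 (2E)-2-[(2R)-1-[4-(benzyloxy)-3,5-dimethoxyphenyl]-3-hydroxypropan-2-yl]-3-[4-(benzyloxy)-3-methoxyphenyl]-N-methoxy-N-methylprop-2-enamide
Product: 13 (2E)-2-[(2R)-1-[4-(benzyloxy)-3,5-dimethoxyphenyl]-3-[(tert-butyldimethylsilyl)oxy]propan-2-yl]-3-[4-(benzyloxy)-3-methoxyphenyl]-N-methoxy-N-methylprop-2-enamide
Conditions: TBSCl, imidazole, DMF, 0 °C to rt
Reagents that add atoms: tert-butyldimethylsilyl chloride, CC(C)(C)[Si](C)(C)Cl
Why: Silylation of the primary alcohol stops relactonisation and keeps C5–O masked until step 15.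

Step 9
Reactants: 13 (2E)-2-[(2R)-1-[4-(benzyloxy)-3,5-dimethoxyphenyl]-3-[(tert-butyldimethylsilyl)oxy]propan-2-yl]-3-[4-(benzyloxy)-3-methoxyphenyl]-N-methoxy-N-methylprop-2-enamide
Product: 14 (2E)-2-[(2R)-1-[4-(benzyloxy)-3,5-dimethoxyphenyl]-3-[(tert-butyldimethylsilyl)oxy]propan-2-yl]-3-[4-(benzyloxy)-3-methoxyphenyl]prop-2-enal
Conditions: iBu2AlH, THF, −78 °C; aq. KNaC4H4O6
Reagents that add atoms: none
Why: Hydride reduction of a Weinreb amide stops at the chelated hemiaminal, which releases the enal only on work-up, so neither over-reduction nor conjugate reduction is expected.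

Step 10
Reactants: 14 (2E)-2-[(2R)-1-[4-(benzyloxy)-3,5-dimethoxyphenyl]-3-[(tert-butyldimethylsilyl)oxy]propan-2-yl]-3-[4-(benzyloxy)-3-methoxyphenyl]prop-2-enal
Product: 15 (2E)-2-[(2R)-1-[4-(benzyloxy)-3,5-dimethoxyphenyl]-3-[(tert-butyldimethylsilyl)oxy]propan-2-yl]-3-[4-(benzyloxy)-3-methoxyphenyl]prop-2-en-1-ol
Conditions: NaBH4, CeCl3·7H2O, MeOH, 0 °C
Reagents that add atoms: none
Why: Luche 1,2-reduction converts the enal into the allylic alcohol without attack at the β-carbon and without E/Z isomerisation.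

Step 11
Reactants: 15 (2E)-2-[(2R)-1-[4-(benzyloxy)-3,5-dimethoxyphenyl]-3-[(tert-butyldimethylsilyl)oxy]propan-2-yl]-3-[4-(benzyloxy)-3-methoxyphenyl]prop-2-en-1-ol
Product: 16 [(2S,3S)-3-[4-(benzyloxy)-3-methoxyphenyl]-2-[(2S)-1-[4-(benzyloxy)-3,5-dimethoxyphenyl]-3-[(tert-butyldimethylsilyl)oxy]propan-2-yl]oxiran-2-yl]methanol
Conditions: Ti(OiPr)4 (0.2 equiv), L-(+)-diethyl tartrate (0.25 equiv), tBuOOH (anhydrous, 2 equiv), 4 Å sieves, CH2Cl2, −25 °C; aq. NaOH/brine work-up
Reagents that add atoms: tert-butyl hydroperoxide, CC(C)(C)OO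
Why: The allylic alkoxide of 15 and tert-butyl hydroperoxide exchange onto the tartrate-bridged dimer of tetravalent titanium, and the bound peroxide oxygen is passed in one concerted syn event to the C3=C7 alkene, so the oxirane closes by oxygen-atom transfer with both C–O bonds on one face and no ring of the target is formed. The closest known reaction type is the Katsuki–Sharpless epoxidation of (E)-2,3-disubstituted 3-aryl allylic alcohols such as (E)-2,3-diphenylprop-2-en-1-ol. With L-(+)-tartrate, E-allylic alcohols give (2S,3S)-oxiranylmethanols, and since the priority order at both oxirane carbons of 16 is the same as in those models, this is the face that makes C3 S (its oxygen on the side that is cis to the ring B benzyl arm once ring C is closed) and C7 S; the tartrate sets both centres and the E geometry fixes their relative configuration. The step needs enantiofacial control that overrides the neighbouring C4 centre, which the open chain allows because no ring shields either face, and the only alkene in the molecule is the one carrying the directing CH2OH. Survival of the acid-labile para-benzyloxyphenyl oxirane should be secured by the substoichiometric titanium loading with sieves, the low temperature and the basic work-up, the crude epoxy alcohol being carried on at once.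

Step 12
Reactants: 16 [(2S,3S)-3-[4-(benzyloxy)-3-methoxyphenyl]-2-[(2S)-1-[4-(benzyloxy)-3,5-dimethoxyphenyl]-3-[(tert-butyldimethylsilyl)oxy]propan-2-yl]oxiran-2-yl]methanol
Product: 17 (2S,3S)-2-{[4-(benzyloxy)-3-methoxyphenyl]methyl}-3-{[4-(benzyloxy)-3,5-dimethoxyphenyl]methyl}-4-[(tert-butyldimethylsilyl)oxy]butane-1,2-diol
Conditions: iBu2AlH (5 equiv), CH2Cl2, −78 to 0 °C; aq. KNaC4H4O6
Reagents that add atoms: none
Why: In this C3-selective reductive opening of a 2,3-epoxy alcohol, the aluminium alkoxide activates the oxirane and hydride enters at the benzylic carbon C7, whose C–O bond is weakened by ring A while the other oxirane carbon is fully substituted; the C3–O bond is not broken, so the carbinol configuration is kept.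

Step 13
Reactants: 17 (2S,3S)-2-{[4-(benzyloxy)-3-methoxyphenyl]methyl}-3-{[4-(benzyloxy)-3,5-dimethoxyphenyl]methyl}-4-[(tert-butyldimethylsilyl)oxy]butane-1,2-diol
Product: 18 (2S,3S)-2-{[4-(benzyloxy)-3-methoxyphenyl]methyl}-3-{[4-(benzyloxy)-3,5-dimethoxyphenyl]methyl}-4-[(tert-butyldimethylsilyl)oxy]-2-hydroxybutanal
Conditions: SO3·pyridine, DMSO, iPr2NEt, CH2Cl2, 0 °C
Reagents that add atoms: none
Why: Parikh–Doering oxidation converts the primary alcohol into the aldehyde; the tertiary alcohol cannot be oxidised and activated DMSO does not cleave 1,2-diols.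

Step 14
Reactants: 18 (2S,3S)-2-{[4-(benzyloxy)-3-methoxyphenyl]methyl}-3-{[4-(benzyloxy)-3,5-dimethoxyphenyl]methyl}-4-[(tert-butyldimethylsilyl)oxy]-2-hydroxybutanal
Product: 19 (2S,3S)-2-{[4-(benzyloxy)-3-methoxyphenyl]methyl}-3-{[4-(benzyloxy)-3,5-dimethoxyphenyl]methyl}-4-[(tert-butyldimethylsilyl)oxy]-2-hydroxybutanoic acid
Conditions: NaClO2, NaH2PO4, 2-methyl-2-butene, tBuOH/H2O, 0 °C to rt
Reagents that add atoms: sodium chlorite, [Na+].[O-]Cl=O
Why: Pinnick oxidation takes the aldehyde to the acid under buffered conditions, with the alkene scavenger trapping hypochlorous acid before it can chlorinate the electron-rich rings.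

Step 15
Reactants: 19 (2S,3S)-2-{[4-(benzyloxy)-3-methoxyphenyl]methyl}-3-{[4-(benzyloxy)-3,5-dimethoxyphenyl]methyl}-4-[(tert-butyldimethylsilyl)oxy]-2-hydroxybutanoic acid
Product: 21 (3S,4S)-3-{[4-(benzyloxy)-3-methoxyphenyl]methyl}-4-{[4-(benzyloxy)-3,5-dimethoxyphenyl]methyl}-3-hydroxyoxolan-2-one, via dihydroxy acid 20 (not isolated)
Conditions: 2 M aq. HCl, THF, rt to 40 °C
Reagents that add atoms: none
Why: Acid hydrolysis of the primary silyl ether frees C5–OH, and the resulting γ-hydroxy acid should lactonise under the same acid (5-exo-trig), the tertiary non-benzylic alcohol and both stereocentres being untouched.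

Step 16
Reactants: 21 (3S,4S)-3-{[4-(benzyloxy)-3-methoxyphenyl]methyl}-4-{[4-(benzyloxy)-3,5-dimethoxyphenyl]methyl}-3-hydroxyoxolan-2-one
Product: 22 (3S,4S)-3-hydroxy-3-[(4-hydroxy-3-methoxyphenyl)methyl]-4-[(4-hydroxy-3,5-dimethoxyphenyl)methyl]oxolan-2-one (CNP0315014.1)
Conditions: H2 (1 atm), 10% Pd/C, EtOAc/MeOH, rt
Reagents that add atoms: none
Why: Hydrogenolysis cleaves both aryl benzyl ethers, while the tertiary alcohol is only homobenzylic and the lactone C–O bond is not benzylic, so nothing else should be reduced.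

**Compound list**

1 | syringaldehyde | COc1cc(C=O)cc(OC)c1O | starting material
2 | 4-(benzyloxy)-3,5-dimethoxybenzaldehyde | COc1cc(C=O)cc(OC)c1OCc1ccccc1 | intermediate
3 | dimethyl succinate | COC(=O)CCC(=O)OC | starting material
4 | (3E)-4-[4-(benzyloxy)-3,5-dimethoxyphenyl]-3-(methoxycarbonyl)but-3-enoic acid | COC(=O)/C(CC(=O)O)=C/c1cc(OC)c(OCc2ccccc2)c(OC)c1 | intermediate
5 | (3R)-4-[4-(benzyloxy)-3,5-dimethoxyphenyl]-3-(methoxycarbonyl)butanoic acid | COC(=O)[C@H](Cc1cc(OC)c(OCc2ccccc2)c(OC)c1)CC(=O)O | intermediate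
6 | (3R)-4-[4-(benzyloxy)-3,5-dimethoxyphenyl]-3-(hydroxymethyl)butanoic acid (carboxylate salt in the flask) | OC[C@H](Cc1cc(OC)c(OCc2ccccc2)c(OC)c1)CC(=O)O | intermediate
7 | (4R)-4-{[4-(benzyloxy)-3,5-dimethoxyphenyl]methyl}oxolan-2-one | O=C1OC[C@H](Cc2cc(OC)c(OCc3ccccc3)c(OC)c2)C1 | intermediate
8 | 4-(benzyloxy)-3-methoxybenzaldehyde (O-benzylvanillin) | COc1cc(C=O)ccc1OCc1ccccc1 | starting material
9 | (4R)-3-{[4-(benzyloxy)-3-methoxyphenyl](hydroxy)methyl}-4-{[4-(benzyloxy)-3,5-dimethoxyphenyl]methyl}oxolan-2-one, diastereomer mixture | O=C1OC[C@H](Cc2cc(OC)c(OCc3ccccc3)c(OC)c2)C1C(O)c4ccc(OCc5ccccc5)c(OC)c4 | intermediate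
10 | methanesulfonate of 9 | O=C1OC[C@H](Cc2cc(OC)c(OCc3ccccc3)c(OC)c2)C1C(OS(C)(=O)=O)c4ccc(OCc5ccccc5)c(OC)c4 | intermediate
11 | (3E,4R)-3-{[4-(benzyloxy)-3-methoxyphenyl]methylidene}-4-{[4-(benzyloxy)-3,5-dimethoxyphenyl]methyl}oxolan-2-one | O=C1OC[C@H](Cc2cc(OC)c(OCc3ccccc3)c(OC)c2)/C1=C\c4ccc(OCc5ccccc5)c(OC)c4 | intermediate
12 | (2E)-2-[(2R)-1-[4-(benzyloxy)-3,5-dimethoxyphenyl]-3-hydroxypropan-2-yl]-3-[4-(benzyloxy)-3-methoxyphenyl]-N-methoxy-N-methylprop-2-enamide | CON(C)C(=O)/C(=C/c1ccc(OCc2ccccc2)c(OC)c1)[C@@H](Cc1cc(OC)c(OCc2ccccc2)c(OC)c1)CO | intermediate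
13 | (2E)-2-[(2R)-1-[4-(benzyloxy)-3,5-dimethoxyphenyl]-3-[(tert-butyldimethylsilyl)oxy]propan-2-yl]-3-[4-(benzyloxy)-3-methoxyphenyl]-N-methoxy-N-methylprop-2-enamide | CON(C)C(=O)/C(=C/c1ccc(OCc2ccccc2)c(OC)c1)[C@@H](Cc1cc(OC)c(OCc2ccccc2)c(OC)c1)CO[Si](C)(C)C(C)(C)C | intermediate
14 | (2E)-2-[(2R)-1-[4-(benzyloxy)-3,5-dimethoxyphenyl]-3-[(tert-butyldimethylsilyl)oxy]propan-2-yl]-3-[4-(benzyloxy)-3-methoxyphenyl]prop-2-enal | O=C/C(=C/c1ccc(OCc2ccccc2)c(OC)c1)[C@@H](Cc1cc(OC)c(OCc2ccccc2)c(OC)c1)CO[Si](C)(C)C(C)(C)C | intermediate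
15 | (2E)-2-[(2R)-1-[4-(benzyloxy)-3,5-dimethoxyphenyl]-3-[(tert-butyldimethylsilyl)oxy]propan-2-yl]-3-[4-(benzyloxy)-3-methoxyphenyl]prop-2-en-1-ol | OC/C(=C/c1ccc(OCc2ccccc2)c(OC)c1)[C@@H](Cc1cc(OC)c(OCc2ccccc2)c(OC)c1)CO[Si](C)(C)C(C)(C)C | intermediate
16 | [(2S,3S)-3-[4-(benzyloxy)-3-methoxyphenyl]-2-[(2S)-1-[4-(benzyloxy)-3,5-dimethoxyphenyl]-3-[(tert-butyldimethylsilyl)oxy]propan-2-yl]oxiran-2-yl]methanol | OC[C@@]1(O[C@H]1c2ccc(OCc3ccccc3)c(OC)c2)[C@@H](Cc2cc(OC)c(OCc3ccccc3)c(OC)c2)CO[Si](C)(C)C(C)(C)C | intermediate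
17 | (2S,3S)-2-{[4-(benzyloxy)-3-methoxyphenyl]methyl}-3-{[4-(benzyloxy)-3,5-dimethoxyphenyl]methyl}-4-[(tert-butyldimethylsilyl)oxy]butane-1,2-diol | COc1cc(C[C@@](O)(CO)[C@@H](Cc2cc(OC)c(OCc3ccccc3)c(OC)c2)CO[Si](C)(C)C(C)(C)C)ccc1OCc1ccccc1 | intermediate
18 | (2S,3S)-2-{[4-(benzyloxy)-3-methoxyphenyl]methyl}-3-{[4-(benzyloxy)-3,5-dimethoxyphenyl]methyl}-4-[(tert-butyldimethylsilyl)oxy]-2-hydroxybutanal | COc1cc(C[C@@](O)(C=O)[C@@H](Cc2cc(OC)c(OCc3ccccc3)c(OC)c2)CO[Si](C)(C)C(C)(C)C)ccc1OCc1ccccc1 | intermediate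
19 | (2S,3S)-2-{[4-(benzyloxy)-3-methoxyphenyl]methyl}-3-{[4-(benzyloxy)-3,5-dimethoxyphenyl]methyl}-4-[(tert-butyldimethylsilyl)oxy]-2-hydroxybutanoic acid | COc1cc(C[C@@](O)(C(=O)O)[C@@H](Cc2cc(OC)c(OCc3ccccc3)c(OC)c2)CO[Si](C)(C)C(C)(C)C)ccc1OCc1ccccc1 | intermediate
20 | (2S,3S)-2-{[4-(benzyloxy)-3-methoxyphenyl]methyl}-3-{[4-(benzyloxy)-3,5-dimethoxyphenyl]methyl}-2,4-dihydroxybutanoic acid | COc1cc(C[C@@](O)(C(=O)O)[C@@H](Cc2cc(OC)c(OCc3ccccc3)c(OC)c2)CO)ccc1OCc1ccccc1 | intermediate
21 | (3S,4S)-3-{[4-(benzyloxy)-3-methoxyphenyl]methyl}-4-{[4-(benzyloxy)-3,5-dimethoxyphenyl]methyl}-3-hydroxyoxolan-2-one | COc1cc(C[C@@]2(O)C(=O)OC[C@@H]2Cc2cc(OC)c(OCc3ccccc3)c(OC)c2)ccc1OCc1ccccc1 | intermediate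
22 | (3S,4S)-3-hydroxy-3-[(4-hydroxy-3-methoxyphenyl)methyl]-4-[(4-hydroxy-3,5-dimethoxyphenyl)methyl]oxolan-2-one (CNP0315014.1) | COc1cc(C[C@@]2(O)C(=O)OC[C@@H]2Cc2cc(OC)c(O)c(OC)c2)ccc1O | target

**Count**

Total steps: 16. Longest linear sequence: 16 steps (1 to 22 through steps 1–16); 3 and 8 enter as purchased reagents.

**Steps most likely to fail**

Step 11. The para-benzyloxyphenyl oxirane may be opened or rearranged by the Lewis-acidic titanium alkoxide as it forms, turnover at the hindered trisubstituted alkene may be slow, and the C4 centre may erode the facial selectivity. Fallback: setting out from 15, a ketone-catalysed dioxirane epoxidation (Shi epoxidation) would be run with the enantiomer of the fructose-derived ketone (made from L-sorbose), KHSO5 (as 2KHSO5·KHSO4·K2SO4) and K2CO3 in MeCN/dimethoxymethane/water at pH 10.5 and 0 °C. This is the ketone antipode expected, by analogy with (E)-cinnamyl-type alcohols, to give the (2S,3S) sense, and the basic buffered medium spares acid-labile aryl oxiranes. The fallback comes back to the route at 16 directly; no further compound, F0.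

Step 12. Ionisation of the benzylic C–O bond may be followed by a 1,2-shift (semipinacol path) before hydride is delivered, or the silyl ether may be partly lost. Fallback: setting out from 16, hydrogenolysis (H2, Pd/C, EtOAc) would cleave the benzylic oxirane C–O bond and both benzyl ethers to give (2S,3S)-4-[(tert-butyldimethylsilyl)oxy]-2-[(4-hydroxy-3-methoxyphenyl)methyl]-3-[(4-hydroxy-3,5-dimethoxyphenyl)methyl]butane-1,2-diol F1. Selective re-benzylation of the two phenols (BnBr, K2CO3, acetone, reflux; the aliphatic hydroxyls do not react under carbonate) then comes back to the route at 17.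

Step 7. Aminolysis may stall, or the γ-hydroxy amide may close back to the lactone during work-up or chromatography. Fallback: setting out from 11, LiOH in THF/water would open the lactone to lithium (2E)-2-[(2R)-1-[4-(benzyloxy)-3,5-dimethoxyphenyl]-3-hydroxypropan-2-yl]-3-[4-(benzyloxy)-3-methoxyphenyl]prop-2-enoate F2, which is not acidified. Exhaustive silylation (TBSCl, imidazole, DMF) would give tert-butyldimethylsilyl (2E)-2-[(2R)-1-[4-(benzyloxy)-3,5-dimethoxyphenyl]-3-[(tert-butyldimethylsilyl)oxy]propan-2-yl]-3-[4-(benzyloxy)-3-methoxyphenyl]prop-2-enoate F3. K2CO3 in MeOH/THF/water would cleave only the silyl ester to (2E)-2-[(2R)-1-[4-(benzyloxy)-3,5-dimethoxyphenyl]-3-[(tert-butyldimethylsilyl)oxy]propan-2-yl]-3-[4-(benzyloxy)-3-methoxyphenyl]prop-2-enoic acid F4. Carbodiimide coupling (EDC·HCl, HOBt, MeNH(OMe)·HCl, iPr2NEt, CH2Cl2) comes back to the route at 13.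

**Further compounds**

F0 | step 11 | none | none
F1 | step 12 | (2S,3S)-4-[(tert-butyldimethylsilyl)oxy]-2-[(4-hydroxy-3-methoxyphenyl)methyl]-3-[(4-hydroxy-3,5-dimethoxyphenyl)methyl]butane-1,2-diol | COc1cc(C[C@@](O)(CO)[C@@H](Cc2cc(OC)c(O)c(OC)c2)CO[Si](C)(C)C(C)(C)C)ccc1O
F2 | step 7 | lithium (2E)-2-[(2R)-1-[4-(benzyloxy)-3,5-dimethoxyphenyl]-3-hydroxypropan-2-yl]-3-[4-(benzyloxy)-3-methoxyphenyl]prop-2-enoate | [Li+].[O-]C(=O)/C(=C/c1ccc(OCc2ccccc2)c(OC)c1)[C@@H](Cc1cc(OC)c(OCc2ccccc2)c(OC)c1)CO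
F3 | step 7 | tert-butyldimethylsilyl (2E)-2-[(2R)-1-[4-(benzyloxy)-3,5-dimethoxyphenyl]-3-[(tert-butyldimethylsilyl)oxy]propan-2-yl]-3-[4-(benzyloxy)-3-methoxyphenyl]prop-2-enoate | CC(C)(C)[Si](C)(C)OC(=O)/C(=C/c1ccc(OCc2ccccc2)c(OC)c1)[C@@H](Cc1cc(OC)c(OCc2ccccc2)c(OC)c1)CO[Si](C)(C)C(C)(C)C
F4 | step 7 | (2E)-2-[(2R)-1-[4-(benzyloxy)-3,5-dimethoxyphenyl]-3-[(tert-butyldimethylsilyl)oxy]propan-2-yl]-3-[4-(benzyloxy)-3-methoxyphenyl]prop-2-enoic acid | OC(=O)/C(=C/c1ccc(OCc2ccccc2)c(OC)c1)[C@@H](Cc1cc(OC)c(OCc2ccccc2)c(OC)c1)CO[Si](C)(C)C(C)(C)C
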